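A small charge of substrate, 0.020 M, met partner in two flasks, and I had to say what leads at the end of each.

    intermediate C → decomposed reagent (k1 = 9.0 × 10⁻⁵ s⁻¹)
    substrate ⇌ intermediate A (K2 = 0.13, k2 = 2.6 × 10⁻⁴ s⁻¹)
    partner + intermediate B → target (k3 = 0.0066 M⁻¹ s⁻¹)
    partner + intermediate A ⇌ intermediate C (K4 = 15 M⁻¹, k4 = 0.0022 M⁻¹ s⁻¹)
    substrate + partner ⇌ intermediate B (K5 = 4.7 M⁻¹, k5 = 0.0038 M⁻¹ s⁻¹)
    intermediate B → side product (k6 = 7.5 × 10⁻⁴ s⁻¹)

- epsilon: substrate 0.020 M; partner 1.50 equiv; time 4.0 h
- theta: substrate 0.020 M; partner 3.00 equiv; time 4.0 h

1. which of these there is most of at the end, counted by the substrate in it, epsilon (intermediate A / target / substrate / side product)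
2. which of these there is most of at the end, counted by the substrate in it, theta (intermediate A / target / substrate / side product)
3. how much there is at the end of the one of these that leads, in percent of the substrate charged: epsilon
4. how much there is at the end of the one of these that leads, in percent of the substrate charged: theta

I built the flask up one process at a time, in fractions of the charge. First came the main step by itself in epsilon: with partner held at its charge, substrate goes to intermediate B at 0.410 h⁻¹, which leaves 19.4% substrate at the end. Then I let intermediate B fall back, at 2.91 h⁻¹ against 2.7 h⁻¹ onward to side product. With intermediate B in steady state, about half of what forms goes on, and the substrate left rises to 45.4%. Next came target: partner takes intermediate B at a further 0.713 h⁻¹ in epsilon and 1.43 h⁻¹ in theta. In epsilon, intermediate A relaxes against substrate, by that step alone, with a half-life of 0.0852 h, shorter than the 4.0 h of the run, so I treated the two as one pool, of which substrate is 88.5%.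

Partner falls during the run, so I replaced its curve by its mean. With partner as charged, the pool empties at 0.196 h⁻¹ in epsilon and 0.426 h⁻¹ in theta. Each substrate lost takes one partner, and a second for the share going to target. Taking half of that use gives mean partner fractions of 0.781 in epsilon and 0.817 in theta.

I carried one number, the drain constant: the pseudo-first-order constant at which the pool empties, being the substrate share of the pool, times the forward constant and mean partner, times the share of intermediate B that goes on. It came to 0.150 h⁻¹ in epsilon and 0.338 h⁻¹ in theta. Intermediate C leaks from the pool at about 0.0190 h⁻¹ in epsilon, less than the drain, so I set it aside. My answer for epsilon was substrate at 48.6%, ahead of side product at 37.4%. For theta it was side product at 51.8%, ahead of substrate at 22.9%.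

The forecast named substrate at 46% (39% to 53%) in epsilon and side product at 45% (38% to 52%) in theta, holding that with more partner "side product overtakes substrate". It chose my leaders, but its amounts stood below mine, by 2.6 percentage points in epsilon and 6.8 points in theta.

The simulation gave substrate leading epsilon at 46.5%, with side product at 34.9%, and side product leading theta at 47.4%, with substrate at 22.6%; these are the forecast's leaders, with both amounts inside its ranges, and my side product for theta stood 4.4 points above the flask. In epsilon at 1.34 h, intermediate B fell back at 0.89 of the rate at which it went on. Substrate and intermediate A together stood at 52.6% in epsilon, where the drain constant gives 54.9%, and at 25.6% in theta, where it gives 25.9%.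

The numbers come from no measurement; the rest is arithmetic.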